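**Retrosynthetic overview**
1. Target 16 ⇐ two-fold anionic ring contraction (1,2-acyl shift from O to C) of bis(2-methyl-1,3-benzodioxin-4-one) 13: each six-membered acylal ring becomes a five-membered keto-hemiketal ring, forming C2–C3 and C2'–C3' and carrying the acetal configuration into C2/C2'.
2. 13 ⇐ oxidative phenol homocoupling of two molecules of the monomeric (2R)-acetal 12 (C8–C8' biaryl bond).
3. 12 ⇐ catalytic asymmetric acetalization of salicylic acid 10 with acetaldehyde 11 (sets the stereocentre).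
4. 10 ⇐ Hoesch carboxylation of 4,5-dimethoxyresorcinol 6 ⇐ veratrole 2 (lithiation/borylation, then C–H borylation/oxidation) ⇐ catechol 1.
5. Ring order: benzene ring bought; 1,3-dioxinone ring (step 5); biaryl link (step 6); both furanone rings last, by contraction (step 7).

Assumption: the target string fixes only C2 and C2' (both R); the sense of the hindered 7,7'-biaryl axis is not defined there and is not controlled here.

**Route**

Step 1
Reactants: 1 catechol (benzene-1,2-diol)
Product: 2 1,2-dimethoxybenzene (veratrole)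
Conditions: MeI (2.5 equiv), K2CO3 (2.5 equiv), acetone, reflux
Reagents that add atoms: iodomethane, CI
Why: Williamson ether synthesis; both phenoxides are methylated cleanly and no stereocentre is involved.

Step 2
Reactants: 2 1,2-dimethoxybenzene
Product: 4 2-(2,3-dimethoxyphenyl)-4,4,5,5-tetramethyl-1,3,2-dioxaborolane, via aryllithium 3 (not isolated)
Conditions: n-BuLi, TMEDA, Et2O, 0 °C to rt; then 2-isopropoxy-4,4,5,5-tetramethyl-1,3,2-dioxaborolane, −78 °C to rt; H2O
Reagents that add atoms: 2-isopropoxy-4,4,5,5-tetramethyl-1,3,2-dioxaborolane, CC(C)OB1OC(C)(C)C(C)(C)O1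
Why: Directed ortho-metalation next to a methoxy group followed by electrophilic borylation puts boron at C3 of veratrole, the future C6–OH carbon.

Step 3
Reactants: 4 2-(2,3-dimethoxyphenyl)-4,4,5,5-tetramethyl-1,3,2-dioxaborolane
Product: 6 4,5-dimethoxybenzene-1,3-diol, via arene bis(pinacol boronate) 5 (not isolated)
Conditions: B2pin2, [Ir(OMe)(cod)]2 (1.5 mol %), 4,4'-di-tert-butyl-2,2'-bipyridine (3 mol %), THF, 80 °C; then KHSO5 (as the triple salt 2KHSO5·KHSO4·K2SO4), acetone/H2O, 0 °C, 10 min
Reagents that add atoms: potassium peroxymonosulfate, [K+].[O-]S(=O)(=O)OO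
Why: Sterically controlled iridium-catalysed C–H borylation reaches only C5 (the one C–H not ortho to a substituent), and one-pot oxidation of both C–B bonds (borylation/oxidation phenol synthesis) gives the resorcinol.

Step 4
Reactants: 6 4,5-dimethoxybenzene-1,3-diol; 7 trichloroacetonitrile
Product: 10 2,4-dihydroxy-5,6-dimethoxybenzoic acid, via ketiminium chloride 8 (not isolated), via trichloromethyl ketone 9 (not isolated)
Conditions: ZnCl2, HCl (g), Et2O, 0 °C; then H2O, 50 °C; then 2 M NaOH, N2, 0 °C to rt; then cold 2 M HCl to pH 2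
Reagents that add atoms: water, O; sodium hydroxide, [Na+].[OH-]
Why: Houben–Hoesch acylation goes para to one free OH and ortho to the other (C6 of 6, as with 5-substituted resorcinols), and haloform-type cleavage of the trichloromethyl ketone releases the acid, which is kept cold because it decarboxylates easily.

Step 5
Reactants: 10 2,4-dihydroxy-5,6-dimethoxybenzoic acid; 11 acetaldehyde
Product: 12 (2R)-7-hydroxy-5,6-dimethoxy-2-methyl-4H-1,3-benzodioxin-4-one
Conditions: acetaldehyde (3 equiv), 3,3'-bis(2,4,6-triisopropylphenyl)-1,1'-binaphthyl-2,2'-diyl N-(trifluoromethylsulfonyl)phosphoramide (5 mol %, whichever enantiomer leads to the (2R)-acetal), 5 Å molecular sieves, CHCl3, −40 °C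
Reagents that add atoms: none
Why: Proposed new method: enantioselective O,O-acetalization of a salicylic acid with an aldehyde under chiral Brønsted acid catalysis, in which condensation passes through an oxocarbenium/chiral-anion ion pair and the ring-closing C–O bond forms on one face to set C2 as R (the sense of induction must be confirmed in the first run); the closest known reactions are the chiral phosphoramide-catalysed N,O-acetalization of salicylamides with aldehydes and the catalytic asymmetric acetalization and transacetalization of diols.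

Step 6
Reactants: 12 (2R)-7-hydroxy-5,6-dimethoxy-2-methyl-4H-1,3-benzodioxin-4-one (first molecule); 12 (2R)-7-hydroxy-5,6-dimethoxy-2-methyl-4H-1,3-benzodioxin-4-one (second molecule)
Product: 13 (2R,2'R)-7,7'-dihydroxy-5,5',6,6'-tetramethoxy-2,2'-dimethyl-4H,4'H-[8,8'-bi-1,3-benzodioxine]-4,4'-dione
Conditions: Na2S2O8 (0.6 equiv per 12, that is 1.2 equiv per dimer formed), FeSO4·7H2O (5 mol %), acetone/H2O, 50 °C
Reagents that add atoms: the second molecule of 12 named under Reactants ((2R)-7-hydroxy-5,6-dimethoxy-2-methyl-4H-1,3-benzodioxin-4-one), C[C@@H]1Oc2cc(O)c(OC)c(OC)c2C(=O)O1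
Why: Oxidative phenol homocoupling of the dehydrodivanillin type (2 × 12 → 13, each molecule losing its C8–H to the oxidant), in which the para-acyl ortho-methoxy phenol can form a C–C bond only at C8 (its single ring C–H); the acetal centres are untouched, and removing the minor heterochiral dimer raises the enantiopurity of the 2R,2'R product above that of 12.

Step 7
Reactants: 13 (2R,2'R)-7,7'-dihydroxy-5,5',6,6'-tetramethoxy-2,2'-dimethyl-4H,4'H-[8,8'-bi-1,3-benzodioxine]-4,4'-dione
Product: 16 (2R,2'R)-2,2',6,6'-tetrahydroxy-4,4',5,5'-tetramethoxy-2,2'-dimethyl-[7,7'-bi-1-benzofuran]-3,3'(2H,2'H)-dione, via bis(aryl silyl ether) 14 (not isolated), via tetrakis(silyl) bis-ketal 15 (not isolated)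
Conditions: Me3SiCl (8 equiv), LiTMP (lithium 2,2,6,6-tetramethylpiperidide, 5 equiv, added last), THF, −78 °C; then citric acid, MeOH/THF/H2O, 0 °C
Reagents that add atoms: none
Why: Proposed new method: after in-situ silylation of the phenols, LiTMP removes the acetal C2–H (the rings carry no other acidic C–H) and the configurationally stable α,α-dioxy carbanion attacks the adjacent lactone carbonyl faster than it inverts, a 1,2-acyl shift from O to C with retention that contracts the six-membered acylal to the five-membered keto-hemiketal alkoxide; Me3SiCl traps this alkoxide before it can open to the achiral diketone phenoxide, and mild acid then cleaves only O–Si bonds, so (2R)-acetal gives (2R)-hemiketal; the closest known reactions are the retentive 1,2-acyl and 1,2-carbamoyl shifts of α-lithiated benzoates and carbamates (acyl [1,2]-Wittig type) and lithium amide/Me3SiCl in-situ quench.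

**Compound list**
1 | catechol (benzene-1,2-diol) | Oc1ccccc1O | starting material
2 | 1,2-dimethoxybenzene (veratrole) | COc1ccccc1OC | intermediate
3 | (2,3-dimethoxyphenyl)lithium (aryllithium) | [Li]c1cccc(OC)c1OC | intermediate
4 | 2-(2,3-dimethoxyphenyl)-4,4,5,5-tetramethyl-1,3,2-dioxaborolane | COc1cccc(B2OC(C)(C)C(C)(C)O2)c1OC | intermediate
5 | 2,2'-(4,5-dimethoxy-1,3-phenylene)bis(4,4,5,5-tetramethyl-1,3,2-dioxaborolane) (arene bis(pinacol boronate)) | COc1cc(B2OC(C)(C)C(C)(C)O2)cc(B3OC(C)(C)C(C)(C)O3)c1OC | intermediate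
6 | 4,5-dimethoxybenzene-1,3-diol | COc1cc(O)cc(O)c1OC | intermediate
7 | trichloroacetonitrile | ClC(Cl)(Cl)C#N | starting material
8 | 2,2,2-trichloro-1-(2,4-dihydroxy-5,6-dimethoxyphenyl)ethan-1-iminium chloride (ketiminium chloride) | [Cl-].[NH2+]=C(c1c(O)cc(O)c(OC)c1OC)C(Cl)(Cl)Cl | intermediate
9 | 2,2,2-trichloro-1-(2,4-dihydroxy-5,6-dimethoxyphenyl)ethan-1-one (trichloromethyl ketone) | O=C(c1c(O)cc(O)c(OC)c1OC)C(Cl)(Cl)Cl | intermediate
10 | 2,4-dihydroxy-5,6-dimethoxybenzoic acid | OC(=O)c1c(O)cc(O)c(OC)c1OC | intermediate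
11 | acetaldehyde | CC=O | starting material
12 | (2R)-7-hydroxy-5,6-dimethoxy-2-methyl-4H-1,3-benzodioxin-4-one | C[C@@H]1Oc2cc(O)c(OC)c(OC)c2C(=O)O1 | intermediate
13 | (2R,2'R)-7,7'-dihydroxy-5,5',6,6'-tetramethoxy-2,2'-dimethyl-4H,4'H-[8,8'-bi-1,3-benzodioxine]-4,4'-dione | C[C@@H]1Oc2c(-c3c(O)c(OC)c(OC)c4c3O[C@@H](C)OC4=O)c(O)c(OC)c(OC)c2C(=O)O1 | intermediate
14 | (2R,2'R)-5,5',6,6'-tetramethoxy-2,2'-dimethyl-7,7'-bis(trimethylsilyloxy)-4H,4'H-[8,8'-bi-1,3-benzodioxine]-4,4'-dione (bis(aryl silyl ether)) | C[C@@H]1Oc2c(-c3c(O[Si](C)(C)C)c(OC)c(OC)c4c3O[C@@H](C)OC4=O)c(O[Si](C)(C)C)c(OC)c(OC)c2C(=O)O1 | intermediate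
15 | (2S,2'S)-4,4',5,5'-tetramethoxy-2,2'-dimethyl-2,2',6,6'-tetrakis(trimethylsilyloxy)-[7,7'-bi-1-benzofuran]-3,3'(2H,2'H)-dione (tetrakis(silyl) bis-ketal; descriptor S only because OSi outranks the ring oxygen, spatial arrangement as in 16) | COc1c(O[Si](C)(C)C)c(-c2c(O[Si](C)(C)C)c(OC)c(OC)c3c2O[C@@](C)(O[Si](C)(C)C)C3=O)c2c(c1OC)C(=O)[C@](C)(O[Si](C)(C)C)O2 | intermediate
16 | (2R,2'R)-2,2',6,6'-tetrahydroxy-4,4',5,5'-tetramethoxy-2,2'-dimethyl-[7,7'-bi-1-benzofuran]-3,3'(2H,2'H)-dione (CNP0171547.1) | COc1c(O)c(-c2c(O)c(OC)c(OC)c3c2O[C@@](C)(O)C3=O)c2c(c1OC)C(=O)[C@](C)(O)O2 | target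

**Totals**
Total step count: 7. Longest linear sequence: 7 steps (the route is linear; 7 and 11 enter directly, and step 6 joins two molecules of 12).

**Three steps most likely to fail**

Step 5 (proposed new asymmetric acetalization). Risks: low selectivity with so small an aldehyde, erosion by acid-mediated re-ionization of the acylal, and decarboxylation of 10. Fallback with known chemistry, setting out from 10 and coming back at 12: the standard non-selective benzodioxinone formation (acetaldehyde, (CF3CO)2O/CF3CO2H, 0 °C to rt, aqueous NaHCO3 work-up) gives racemic 7-hydroxy-5,6-dimethoxy-2-methyl-4H-1,3-benzodioxin-4-one F1. Its enantiomers are separated by preparative supercritical-fluid chromatography on an amylose carbamate phase; the 2R enantiomer is 12.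

Step 6 (oxidative dimerization). Risks: the tetra-ortho-substituted biaryl may form slowly, C–O coupling or over-oxidation may compete, and the acidic aqueous medium may hydrolyse the acylal. Fallback, setting out from 12 and coming back at 13: iodination at the only free ring position (N-iodosuccinimide, MeCN, 0 °C) gives (2R)-7-hydroxy-8-iodo-5,6-dimethoxy-2-methyl-4H-1,3-benzodioxin-4-one F2. Benzylation (BnBr, K2CO3, acetone) gives (2R)-7-(benzyloxy)-8-iodo-5,6-dimethoxy-2-methyl-4H-1,3-benzodioxin-4-one F3. Ullmann homocoupling of two molecules of F3 (activated Cu powder, DMF, 130 °C) gives (2R,2'R)-7,7'-bis(benzyloxy)-5,5',6,6'-tetramethoxy-2,2'-dimethyl-4H,4'H-[8,8'-bi-1,3-benzodioxine]-4,4'-dione F4. Hydrogenolysis (H2, Pd/C, EtOAc) returns 13.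

Step 7 (proposed new ring contraction). Risks:
- The acetal C–H may be deprotonated too slowly by LiTMP.
- Me3SiCl may silylate the carbanion at carbon before the acyl shift takes place.
- Silylation of the rearranged alkoxide may lose the race with its ring opening, with loss of configuration.
- The free hemiketal can epimerize through its open diketone form in base or warm protic media, so 16 must be handled cold and under neutral to weakly acidic conditions.

Fallback with known chemistry, setting out from 6 and coming back at 16: Nencki-type acylation of 6 (propanoic acid, BF3·OEt2, 80 °C) gives 1-(2,4-dihydroxy-5,6-dimethoxyphenyl)propan-1-one F5. Riley oxidation (SeO2, dioxane/H2O, reflux) gives 1-(2,4-dihydroxy-5,6-dimethoxyphenyl)propane-1,2-dione F6, which closes spontaneously to racemic 2,6-dihydroxy-4,5-dimethoxy-2-methyl-1-benzofuran-3(2H)-one F7. Oxidative coupling of two molecules of F7 at C7 (Na2S2O8, FeSO4·7H2O, acetone/H2O) gives 2,2',6,6'-tetrahydroxy-4,4',5,5'-tetramethoxy-2,2'-dimethyl-[7,7'-bi-1-benzofuran]-3,3'(2H,2'H)-dione as a mixture of stereoisomers F8. The 2R,2'R isomer 16 is taken from it by preparative chromatography on a chiral stationary phase.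

**Further compounds**
F1 | step 5 | racemic 7-hydroxy-5,6-dimethoxy-2-methyl-4H-1,3-benzodioxin-4-one | CC1Oc2cc(O)c(OC)c(OC)c2C(=O)O1
F2 | step 6 | (2R)-7-hydroxy-8-iodo-5,6-dimethoxy-2-methyl-4H-1,3-benzodioxin-4-one | C[C@@H]1Oc2c(I)c(O)c(OC)c(OC)c2C(=O)O1
F3 | step 6 | (2R)-7-(benzyloxy)-8-iodo-5,6-dimethoxy-2-methyl-4H-1,3-benzodioxin-4-one | C[C@@H]1Oc2c(I)c(OCc3ccccc3)c(OC)c(OC)c2C(=O)O1
F4 | step 6 | (2R,2'R)-7,7'-bis(benzyloxy)-5,5',6,6'-tetramethoxy-2,2'-dimethyl-4H,4'H-[8,8'-bi-1,3-benzodioxine]-4,4'-dione | C[C@@H]1Oc2c(-c3c(OCc5ccccc5)c(OC)c(OC)c4c3O[C@@H](C)OC4=O)c(OCc3ccccc3)c(OC)c(OC)c2C(=O)O1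
F5 | step 7 | 1-(2,4-dihydroxy-5,6-dimethoxyphenyl)propan-1-one | CCC(=O)c1c(O)cc(O)c(OC)c1OC
F6 | step 7 | 1-(2,4-dihydroxy-5,6-dimethoxyphenyl)propane-1,2-dione | CC(=O)C(=O)c1c(O)cc(O)c(OC)c1OC
F7 | step 7 | racemic 2,6-dihydroxy-4,5-dimethoxy-2-methyl-1-benzofuran-3(2H)-one | COc1c(O)cc2OC(C)(O)C(=O)c2c1OC
F8 | step 7 | 2,2',6,6'-tetrahydroxy-4,4',5,5'-tetramethoxy-2,2'-dimethyl-[7,7'-bi-1-benzofuran]-3,3'(2H,2'H)-dione, mixture of stereoisomers | COc1c(O)c(-c2c(O)c(OC)c(OC)c3c2OC(C)(O)C3=O)c2c(c1OC)C(=O)C(C)(O)O2
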